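**Plan**
1. Target numbering (7-oxabicyclo[4.1.0]hept-3-en-2-one): C1 oxirane carbon bearing the side chain, C2 ketone, C3 =CH, C4 C–OMe, C5 CHOH, C6 oxirane CH, O7.
2. Cuts: the O–CH3 bond at C4 (back to the 2,4-dione); the ring bond C2–C3 (back to a γ-lactone joining C2 to O5, with C4–C3 as an acetyl group on C5); C4–C5 (acetyl anion plus aldehyde); the oxirane C1–O7–C6 (Z-allylic alcohol); C1=C6 (olefination); C1–CH2 of the side chain (alkylation).
3. Forward: the chain is joined first (side chain to C1, then C1=C6), the oxirane is closed next, C5 receives C4–C3 and is tied to C2 as a temporary lactone ring, and the six-membered carbocycle is closed last through C2–C3; O-methylation ends the route.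
4. Enabling feature: C2 and C5 sit cis on the oxirane (on C1 and C6), so C2 can be tied to the C5 oxygen as a five-membered lactone that holds the acyl carbon C2 next to the methyl enolate carbon C3 of the C5 acetyl group; O→C acyl transfer then closes the ring and frees the C5 hydroxyl without a protecting group.
5. Stereochemistry: C1 and C6 from Sharpless epoxidation (diethyl L-tartrate) of the Z-olefin made by Still–Gennari olefination; C5 from Felkin–Anh addition to the oxiranyl aldehyde; none of the three is touched afterwards.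

Key step: step 8

Remark: in the names, farnesyl means (2E,6E)-3,7,11-trimethyldodeca-2,6,10-trien-1-yl; aldehyde 4 is sold as an aqueous solution and is assumed to be extracted and dried before use.

Step 1
Reactants: 1 (2E,6E)-farnesyl bromide; 2 methyl 2-[bis(2,2,2-trifluoroethoxy)phosphoryl]acetate
Product: 3 methyl 2-[bis(2,2,2-trifluoroethoxy)phosphoryl]-2-farnesylacetate (racemic)
Conditions: NaH (1.0 equiv), 2 (1.2 equiv), THF/DMF, 0 °C; then 1, 0 °C → rt
Reagents that add atoms: none
Why: SN2 C-alkylation of the stabilised phosphonoacetate anion at the primary allylic carbon of 1 (malonate-type alkylation) should leave the 2E,6E olefins untouched, and the new stereocentre is racemic and disappears in step 2.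

Step 2
Reactants: 3 methyl 2-[bis(2,2,2-trifluoroethoxy)phosphoryl]-2-farnesylacetate; 4 2,2-dimethoxyacetaldehyde
Product: 5 methyl (2Z)-2-farnesyl-4,4-dimethoxybut-2-enoate
Conditions: KN(SiMe3)2, 18-crown-6, THF, −78 °C; then 4, −78 °C
Reagents that add atoms: none
Why: Still–Gennari variant of the Horner–Wadsworth–Emmons olefination, in which fast irreversible collapse of the syn oxaphosphetane from the trifluoroethyl phosphonate should give the Z-trisubstituted enoate, with the ester carbon cis to the acetal carbon as the later cis-fused ring requires.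

Step 3
Reactants: 5 methyl (2Z)-2-farnesyl-4,4-dimethoxybut-2-enoate
Product: 6 (2Z)-2-farnesyl-4,4-dimethoxybut-2-en-1-ol
Conditions: iBu2AlH (2.5 equiv), CH2Cl2, −78 °C; aq. KNaC4H4O6 work-up
Reagents that add atoms: none
Why: 1,2-reduction of the enoate to the primary allylic alcohol by the aluminium hydride at low temperature should preserve the Z geometry and the acetal.

Step 4
Reactants: 6 (2Z)-2-farnesyl-4,4-dimethoxybut-2-en-1-ol
Product: 7 [(2S,3S)-3-(dimethoxymethyl)-2-farnesyloxiran-2-yl]methanol
Conditions: Ti(OiPr)4 (10 mol%), diethyl L-(+)-tartrate (12 mol%), t-BuOOH (2 equiv), 4 Å molecular sieves, CH2Cl2, −20 °C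
Reagents that add atoms: tert-butyl hydroperoxide CC(C)(C)OO
Why: Sharpless asymmetric epoxidation, in which the titanium tartrate complex binds the allylic hydroxyl so that only the allylic olefin (not the three side-chain olefins) is epoxidised, diethyl L-tartrate directs the oxygen to the face that gives the (2S,3S)-oxirane (C1 and C6 of the target), and the Z geometry is carried over stereospecifically into the cis relation of CH2OH and the acetal carbon.

Step 5
Reactants: 7 [(2S,3S)-3-(dimethoxymethyl)-2-farnesyloxiran-2-yl]methanol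
Product: 8 (2R,3S)-3-(dimethoxymethyl)-2-farnesyloxirane-2-carboxylic acid
Conditions: TEMPO (20 mol%), PhI(OAc)2 (2.2 equiv), MeCN/aq. NaH2PO4–Na2HPO4 buffer (pH 7), 0 °C → rt
Reagents that add atoms: water O
Why: TEMPO-catalysed oxidation with PhI(OAc)2 in aqueous acetonitrile should take the primary alcohol through the aldehyde hydrate to the carboxylic acid under near-neutral conditions that leave the trisubstituted olefins, the oxirane and the acetal alone.

Step 6
Reactants: 8 (2R,3S)-3-(dimethoxymethyl)-2-farnesyloxirane-2-carboxylic acid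
Product: 9 (1R,5S)-1-farnesyl-4-hydroxy-3,6-dioxabicyclo[3.1.0]hexan-2-one (lactol form of the cis formyl acid)
Conditions: 1 M HCl, THF, 0 °C → rt
Reagents that add atoms: water O
Why: Acid hydrolysis of the dimethyl acetal, in which the oxirane is deactivated towards ionisation by the carboxyl group on one carbon and the acetal carbon on the other, and the neighbouring carboxyl traps the freed aldehyde as the five-membered lactol (pseudo acid), as 2-formylbenzoic acid does.

Step 7
Reactants: 9 (1R,5S)-1-farnesyl-4-hydroxy-3,6-dioxabicyclo[3.1.0]hexan-2-one; 10 ethyl vinyl ether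
Product: 13 (1R,4S,5R)-4-acetyl-1-farnesyl-3,6-dioxabicyclo[3.1.0]hexan-2-one, via dilithium adduct 11 (not isolated), via ethoxyvinyl lactone 12 (not isolated)
Conditions: 10, t-BuLi, THF, −78 → 0 °C [CH2=C(OEt)Li, 2.3 equiv]; 9, THF, −78 °C; then 1 M HCl, 0 °C → rt
Reagents that add atoms: water O
Why: Addition of an acetyl anion equivalent (polarity-reversed acetaldehyde) to a pseudo acid, as Grignard reagents add to 2-formylbenzoic acid, in which the first equivalent opens the lactol to the lithium carboxylate aldehyde, the second adds to the aldehyde anti to the oxirane C–O bond (Felkin–Anh, the usual sense for cis-α,β-epoxy aldehydes) to set the carbinol carbon (C5 of the target) as S, and aqueous acid then hydrolyses the enol ether to the methyl ketone and lactonises the cis hydroxy acid.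

Step 8
Reactants: 13 (1R,4S,5R)-4-acetyl-1-farnesyl-3,6-dioxabicyclo[3.1.0]hexan-2-one
Product: 16 (1R,5S,6R)-1-farnesyl-5-hydroxy-7-oxabicyclo[4.1.0]heptane-2,4-dione, via lithium enolate 14 (not isolated), via bridged alkoxide 15 (not isolated)
Conditions: LiN(SiMe3)2 (2.5 equiv), THF, −78 °C (slow addition of 13, 0.01 M) → −20 °C; then cold 0.5 M HCl to pH 3
Reagents that add atoms: none
Why: LiN(SiMe3)2 should remove a proton from the acetyl CH3 (the kinetic site of α-oxygenated methyl ketones) to give enolate 14, whose carbon (C3, target numbering) adds to the lactone carbonyl (C2) from the face anti to the oxirane oxygen to give the bridged hemiketal alkoxide 15; this collapses by cleavage of the C2–O(lactone) bond, which frees the C5 alkoxide, relieves the strain of the oxirane-fused lactone and of the bridge, and is pulled forward by deprotonation of the new 1,3-dione. The closest known reaction type is the intramolecular Claisen (Dieckmann) acylation in its O→C acyl-transfer form, the Baker–Venkataraman rearrangement of acyloxy ketones, here with a lactone as acyl donor. The carbocycle closes in the 6-(enolendo)-exo-trig mode, and no other ring size is open to the enolate because C2 and the acetyl-bearing C5 are fixed cis on the oxirane. No stereocentre is created: C1 and C6 are not touched, and C5 keeps its configuration because its C–H is not removed under kinetic control. The step needs site-selective enolisation (CH3, not C5–H, whose removal would open the oxirane by β-elimination) and intramolecular rather than intermolecular acylation; excess hindered base at −78 °C with slow inverse addition at high dilution should secure both.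

Step 9
Reactants: 16 (1R,5S,6R)-1-farnesyl-5-hydroxy-7-oxabicyclo[4.1.0]heptane-2,4-dione
Product: 17 yanuthone X2, (1R,5S,6R)-5-hydroxy-4-methoxy-1-[(2E,6E)-3,7,11-trimethyldodeca-2,6,10-trien-1-yl]-7-oxabicyclo[4.1.0]hept-3-en-2-one
Conditions: MeOH, (1S)-camphor-10-sulfonic acid (5 mol%), 3 Å molecular sieves, 0 °C → rt
Reagents that add atoms: methanol CO
Why: Acid-catalysed enol etherification of a cyclic 1,3-dione under equilibrating conditions, in which methanol should condense at C4, the carbonyl flanked by the secondary carbinol, not at C2 beside the fully substituted oxirane carbon (the regiochemistry expected by analogy with 4,4-disubstituted cyclohexane-1,3-diones), while the oxirane, deactivated by the adjacent carbonyl, and the C5 hydroxyl should stay untouched.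

**Compound list**
1 | (2E,6E)-farnesyl bromide, (2E,6E)-1-bromo-3,7,11-trimethyldodeca-2,6,10-triene | BrC/C=C(\C)CC/C=C(\C)CCC=C(C)C | starting material
2 | methyl 2-[bis(2,2,2-trifluoroethoxy)phosphoryl]acetate | COC(=O)CP(=O)(OCC(F)(F)F)OCC(F)(F)F | starting material
3 | methyl 2-[bis(2,2,2-trifluoroethoxy)phosphoryl]-2-farnesylacetate (racemic) | COC(=O)C(C/C=C(\C)CC/C=C(\C)CCC=C(C)C)P(=O)(OCC(F)(F)F)OCC(F)(F)F | intermediate
4 | 2,2-dimethoxyacetaldehyde | COC(OC)C=O | starting material
5 | methyl (2Z)-2-farnesyl-4,4-dimethoxybut-2-enoate | COC(=O)/C(C/C=C(\C)CC/C=C(\C)CCC=C(C)C)=C\C(OC)OC | intermediate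
6 | (2Z)-2-farnesyl-4,4-dimethoxybut-2-en-1-ol | OC/C(C/C=C(\C)CC/C=C(\C)CCC=C(C)C)=C\C(OC)OC | intermediate
7 | [(2S,3S)-3-(dimethoxymethyl)-2-farnesyloxiran-2-yl]methanol | OC[C@]1(C/C=C(\C)CC/C=C(\C)CCC=C(C)C)O[C@@H]1C(OC)OC | intermediate
8 | (2R,3S)-3-(dimethoxymethyl)-2-farnesyloxirane-2-carboxylic acid | OC(=O)[C@]1(C/C=C(\C)CC/C=C(\C)CCC=C(C)C)O[C@@H]1C(OC)OC | intermediate
9 | (1R,5S)-1-farnesyl-4-hydroxy-3,6-dioxabicyclo[3.1.0]hexan-2-one, both C4 epimers, lactol form of (2R,3S)-2-farnesyl-3-formyloxirane-2-carboxylic acid | O=C1[C@]2(C/C=C(\C)CC/C=C(\C)CCC=C(C)C)O[C@@H]2C(O)O1 | intermediate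
10 | ethyl vinyl ether (ethoxyethene) | C=COCC | starting material
11 | dilithium (2R,3R)-3-[(1S)-2-ethoxy-1-oxidoprop-2-en-1-yl]-2-farnesyloxirane-2-carboxylate (not isolated) | [Li+].[Li+].[O-]C(=O)[C@]1(C/C=C(\C)CC/C=C(\C)CCC=C(C)C)O[C@@H]1[C@@H](C(=C)OCC)[O-] | intermediate
12 | (1R,4S,5R)-4-(1-ethoxyethenyl)-1-farnesyl-3,6-dioxabicyclo[3.1.0]hexan-2-one (not isolated) | O=C1[C@]2(C/C=C(\C)CC/C=C(\C)CCC=C(C)C)O[C@@H]2[C@@H](C(=C)OCC)O1 | intermediate
13 | (1R,4S,5R)-4-acetyl-1-farnesyl-3,6-dioxabicyclo[3.1.0]hexan-2-one | O=C1[C@]2(C/C=C(\C)CC/C=C(\C)CCC=C(C)C)O[C@@H]2[C@@H](C(C)=O)O1 | intermediate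
14 | lithium 1-[(1R,2S,5R)-5-farnesyl-4-oxo-3,6-dioxabicyclo[3.1.0]hexan-2-yl]ethen-1-olate, the methyl enolate of 13 (not isolated) | [Li+].O=C1[C@]2(C/C=C(\C)CC/C=C(\C)CCC=C(C)C)O[C@@H]2[C@@H](C(=C)[O-])O1 | intermediate
15 | lithium (1S,2R,4R,5S)-2-farnesyl-6-oxo-3,8-dioxatricyclo[3.2.1.0(2,4)]octan-1-olate, bridged hemiketal alkoxide with the oxirane anti to the keto bridge (not isolated) | [Li+].[O-][C@@]12CC(=O)[C@@H](O1)[C@H]1O[C@@]21C/C=C(\C)CC/C=C(\C)CCC=C(C)C | intermediate
16 | (1R,5S,6R)-1-farnesyl-5-hydroxy-7-oxabicyclo[4.1.0]heptane-2,4-dione | O=C1CC(=O)[C@]2(C/C=C(\C)CC/C=C(\C)CCC=C(C)C)O[C@@H]2[C@@H]1O | intermediate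
17 | yanuthone X2, (1R,5S,6R)-5-hydroxy-4-methoxy-1-[(2E,6E)-3,7,11-trimethyldodeca-2,6,10-trien-1-yl]-7-oxabicyclo[4.1.0]hept-3-en-2-one | COC1=CC(=O)[C@]2(C/C=C(\C)CC/C=C(\C)CCC=C(C)C)O[C@@H]2[C@@H]1O | target

Total step count: 9. Longest linear sequence: 9 steps (from 1 and 2 to 17).

**Steps most likely to fail**

Step 9: methanol may condense at the wrong carbonyl, or the two enol ethers may equilibrate to a mixture (poor regioselectivity of enol ether formation). Fallback, from 16: oxidation of the C5 carbinol (Dess–Martin periodinane, NaHCO3, CH2Cl2, 0 °C) should give the enolised trione (1R,6S)-1-farnesyl-4-hydroxy-7-oxabicyclo[4.1.0]hept-3-ene-2,5-dione F1, in which the only acidic hydroxyl sits on C4. Me3SiCHN2 in MeOH/toluene should then give its methyl ether (1R,6S)-1-farnesyl-4-methoxy-7-oxabicyclo[4.1.0]hept-3-ene-2,5-dione F2. NaBH4 with CeCl3·7H2O in MeOH at −78 °C should reduce the C5 carbonyl (the one not deactivated as a vinylogous ester) from the face anti to the oxirane oxygen, which returns to the route at 17.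

Step 8: ring closure through the strained bridged adduct may be slow, so that intermolecular condensation, or proton transfer to the C5 enolate followed by β-elimination that opens the oxirane, takes over. Fallback, from 9: the addition of CH2=C(OEt)Li is run as in step 7, but the dilithium adduct 11 is not acidified; Et3SiCl caps the alkoxide at −78 °C and MeI in DMF methylates the carboxylate, to give methyl (2R,3R)-3-[(1S)-2-ethoxy-1-(triethylsilyloxy)prop-2-en-1-yl]-2-farnesyloxirane-2-carboxylate F3. Pyridinium p-toluenesulfonate in wet acetone should cleave the enol ether only, giving methyl (2R,3R)-2-farnesyl-3-[(1S)-2-oxo-1-(triethylsilyloxy)propyl]oxirane-2-carboxylate F4. LiN(SiMe3)2 (THF, −78 °C) then closes the ring by an ordinary Dieckmann condensation on the open-chain ester, with no bridged adduct to pass through, to give (1R,5S,6R)-1-farnesyl-5-(triethylsilyloxy)-7-oxabicyclo[4.1.0]heptane-2,4-dione F5, and HF·pyridine removes the silyl group to return to the route at 16.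

Step 4: the epoxidation may be slow and of poor enantiofacial selectivity, because the cis substituent of this 2,3-disubstituted Z-allylic alcohol is the branched acetal carbon. Fallback, from 6: VO(acac)2 with t-BuOOH in CH2Cl2 at 0 °C should epoxidise the allylic olefin alone and give the racemic cis-epoxy alcohol, that is 7 together with its enantiomer [(2R,3R)-3-(dimethoxymethyl)-2-farnesyloxiran-2-yl]methanol F6. Esterification with (2S)-2-methoxy-2-phenylacetic acid (DCC, DMAP) should give the diastereomeric esters [(2S,3S)-3-(dimethoxymethyl)-2-farnesyloxiran-2-yl]methyl (2S)-2-methoxy-2-phenylacetate F7 and [(2R,3R)-3-(dimethoxymethyl)-2-farnesyloxiran-2-yl]methyl (2S)-2-methoxy-2-phenylacetate F8, to be separated by chromatography. K2CO3 in MeOH then cleaves the ester of F7 and returns to the route at 7.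

**Further compounds**
F1 | step 9 | (1R,6S)-1-farnesyl-4-hydroxy-7-oxabicyclo[4.1.0]hept-3-ene-2,5-dione | OC1=CC(=O)[C@]2(C/C=C(\C)CC/C=C(\C)CCC=C(C)C)O[C@@H]2C1=O
F2 | step 9 | (1R,6S)-1-farnesyl-4-methoxy-7-oxabicyclo[4.1.0]hept-3-ene-2,5-dione | COC1=CC(=O)[C@]2(C/C=C(\C)CC/C=C(\C)CCC=C(C)C)O[C@@H]2C1=O
F3 | step 8 | methyl (2R,3R)-3-[(1S)-2-ethoxy-1-(triethylsilyloxy)prop-2-en-1-yl]-2-farnesyloxirane-2-carboxylate | COC(=O)[C@]1(C/C=C(\C)CC/C=C(\C)CCC=C(C)C)O[C@@H]1[C@@H](C(=C)OCC)O[Si](CC)(CC)CC
F4 | step 8 | methyl (2R,3R)-2-farnesyl-3-[(1S)-2-oxo-1-(triethylsilyloxy)propyl]oxirane-2-carboxylate | COC(=O)[C@]1(C/C=C(\C)CC/C=C(\C)CCC=C(C)C)O[C@@H]1[C@@H](C(C)=O)O[Si](CC)(CC)CC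
F5 | step 8 | (1R,5S,6R)-1-farnesyl-5-(triethylsilyloxy)-7-oxabicyclo[4.1.0]heptane-2,4-dione | O=C1CC(=O)[C@]2(C/C=C(\C)CC/C=C(\C)CCC=C(C)C)O[C@@H]2[C@@H]1O[Si](CC)(CC)CC
F6 | step 4 | [(2R,3R)-3-(dimethoxymethyl)-2-farnesyloxiran-2-yl]methanol | OC[C@@]1(C/C=C(\C)CC/C=C(\C)CCC=C(C)C)O[C@H]1C(OC)OC
F7 | step 4 | [(2S,3S)-3-(dimethoxymethyl)-2-farnesyloxiran-2-yl]methyl (2S)-2-methoxy-2-phenylacetate | CO[C@H](C(=O)OC[C@]1(C/C=C(\C)CC/C=C(\C)CCC=C(C)C)O[C@@H]1C(OC)OC)c1ccccc1
F8 | step 4 | [(2R,3R)-3-(dimethoxymethyl)-2-farnesyloxiran-2-yl]methyl (2S)-2-methoxy-2-phenylacetate | CO[C@H](C(=O)OC[C@@]1(C/C=C(\C)CC/C=C(\C)CCC=C(C)C)O[C@H]1C(OC)OC)c1ccccc1
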